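## The problem

Target 13 is 7-hydroxy-3-(4-hydroxyphenyl)-6,8-bis(3-methylbut-2-enyl)chromen-4-one, an isoflavone. Ring A is fused to the pyranone ring C, ring B sits on C3, the hydroxyls are on C7 and C4', and the prenyl groups are on C6 and C8. There is no stereocentre and no stereogenic double bond, so nothing has to be controlled permanently; a centre made on the way only has to be removable. The difficulty is constitutional. Ring A carries substituents on five of its six carbons, both prenyl groups flank the C7 oxygen, and the pyranone must carry the aryl group on C3 and not on C2. The prenyl groups limit the chemistry: a trisubstituted alkene beside a free phenol closes to a chroman in strong acid, takes up electrophilic halogen and does not survive hydrogenolysis. Protecting groups must therefore leave under mild conditions, and ring A should not be halogenated once the side chains are in place. The enabling feature is that C4 is the carbonyl carbon of a salicylaldehyde and C3, once C2=C3 is read as a dehydrated carbinol, is the carbonyl carbon of a 4-oxygenated aryl ketone. The two carbons are tied together through O1 and C2 by a simple phenacyl ether. Both are electrophilic, so joining them calls for polarity reversal at C4, which a carbene catalyst provides.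

## Retrosynthesis

**13 to 12.** The two O–CH2OCH3 bonds are cut last. Acetal protection on O7 and O4' keeps both phenols silent through the basic and carbene-mediated steps, and the O7 phenol between the two prenyl groups is freed only at the end. The forward step must cleave two aryl acetals without adding the new phenol to a neighbouring alkene.

**12 to 11.** The C2=C3 double bond is traced back to a tertiary carbinol at C3. In 11 only C2 carries hydrogens next to the carbinol, so the elimination has one possible direction and its product is the conjugated pyranone. The gain is that 11 is an α-hydroxy ketone, the retron of a benzoin reaction. The forward step is a mild dehydration that ionises nothing else.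

**11 to 10 (key disconnection).** The C3–C4 bond is cut. The neighbouring cut at C4–C4a would need a ring A halide and an organolithium. A cut through C2 (a deoxybenzoin plus a one-carbon unit) would need acylation of a diprenylated resorcinol under Lewis acid, which the prenyl groups do not tolerate. The C3–C4 cut turns the bicyclic ketol into the open-chain keto aldehyde 10, in which both reacting carbons are ordinary carbonyl groups. The forward reaction must make the aldehyde carbon the nucleophile and close a six-membered ring faster than any base-induced aldol reaction.

**10 to 7 and 9.** The O1–C2 ether bond is cut. This nearly halves the molecule into salicylaldehyde 7 (ring A with both prenyl groups) and phenacyl bromide 9 (ring B with C2 and C3). The forward step is one SN2 reaction, which must be run mildly enough that 10 does not cyclise under the alkylation base.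

**9 to 8.** The O4' acetal is removed, giving the purchasable bromoketone 8. The forward step must cap the phenol before it can alkylate itself.

**7 to 5 and 6.** Both side-chain C=C bonds are cut, so that each prenyl group becomes an allyl group and the two isopropylidene ends come from 6. The neighbouring cut, ring carbon to CH2, would mean direct C-prenylation or two cycles through a tertiary allyl ether, each longer or less selective. Allyl groups are placed more easily, and one cross-metathesis converts both. Compound 5 differs from its precursor 4 only by the acetal on O4.

**4 to 3, then 1 and 2.** Both ring-to-allyl bonds at C3 and C5 are cut back to the two O-allyl ethers of 3, which comes from 1 and 2 in one alkylation. The forward step is a twofold Claisen rearrangement in which each allyl group has its own free ortho carbon.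

## Roads not taken

**Alternative 1:** The cut is at the two CH2–CH bonds of the prenyl chains, working on a finished isoflavone.
- Forward step: the purchasable parent isoflavone A2 would be silylated on O4' and aminomethylated twice (Mannich reaction) at C8 and C6. On heating, each aminomethyl group would release an ortho-quinone methide that accepts a 2-methylpropenyl group from an alkenylboronic acid, giving A1. Fluoride then frees O4'.
- Merits: no ring is built, the end is free of acid, and the count could be about five steps, clearly shorter than the chosen nine.
- Weak points: the second aminomethylation at C6 of a 7-hydroxyisoflavone is much less favoured than the first at C8. The liberated amine can add to C2 and open the pyranone. A twofold quinone methide alkenylation on this scaffold has no close model, and dimerisation or hetero-Diels–Alder capture of the quinone methide competes.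
- Comparison: this road is better in step count. The chosen plan sets against it a substitution pattern fixed by connectivity from 1 and steps that each have a close precedent.

**Alternative 2:** The cut is through ring A, at C5–C6 and C8–C8a.
- Forward step: the dienolate of a symmetrical ketone with a prenyl group on each α-carbon would add to an ethoxymethylene malonate with loss of ethoxide. The second α-carbon would then condense onto an ester and the ring would aromatise to resorcylate A3.
- Merits: both prenyl groups and both oxygens are placed by connectivity, without a 200 °C rearrangement and without a ruthenium catalyst. In these respects it is as good as or better than steps 1 to 4.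
- Weak points: the Claisen closure must start from a secondary, prenyl-bearing carbon in a crowded intermediate. The ketone needs about two steps to make. A3 is an ester that must be brought to the aldehyde level and protected on O4 before it can join the route at 7. It is a ring A synthesis only and still needs the pyranone closure.
- Comparison: the count to 7 would be about five to six steps against four from 1, which already has all ring carbons and the aldehyde at the right oxidation level. That is what the chosen plan sets against the cleaner regiochemistry of A3.

**Alternative 3:** The cut is at C4–C4a.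
- Forward step: a ring A aryl bromide carrying a (Z)-β-aryloxy-α-aryl acrylate ester on O1 would undergo bromine–lithium exchange with an alkyllithium at low temperature. The aryllithium would attack the ester and close the pyranone with loss of the ester alkoxide, giving A4, the same compound as 12.
- Merits: the chromone appears directly at the right oxidation level, with no ketol and no dehydration. That is one step fewer at the end and is better than the chosen plan in this respect.
- Weak points: the precursor needs a regiodefined bromination of a ring that already carries two prenyl groups, or a longer detour. The enol ether must be made with defined geometry from a phenol hindered on both sides. The aryllithium can also add to the β-carbon and expel the phenoxide, and the doubly activated ArCH2 protons of the prenyl groups are exposed to a strong base.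
- Comparison: the chosen plan sets against the better redox economy a precursor (10) made from 7 and 9 by one SN2 reaction, and a ring closure that is catalytic, runs near room temperature and needs no halogen on ring A.

Key step: step 7

## Route

Remark: the target has no stereocentre. The single centre created in step 7 (C3 of 11) is made with an achiral carbene, carried as the racemate and removed in step 8.

Step 1
Reactants: 1 2,4-dihydroxybenzaldehyde; 2 allyl bromide (3-bromoprop-1-ene)
Product: 3 2,4-bis(prop-2-enyloxy)benzaldehyde
Conditions: K2CO3 (3 equiv), 2 (2.5 equiv), DMF, 60 °C
Reagents that add atoms: none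
Why: Williamson ether synthesis; excess halide in DMF alkylates the hydrogen-bonded 2-OH as well as the more acidic 4-OH.

Step 2
Reactants: 3 2,4-bis(prop-2-enyloxy)benzaldehyde
Product: 4 2,4-dihydroxy-3,5-bis(prop-2-enyl)benzaldehyde
Conditions: PhNEt2, 200 °C, sealed tube, argon
Reagents that add atoms: none
Why: Twofold aromatic Claisen rearrangement; each allyl group has a free ortho carbon (O4 to C5, O2 to C3) because C1 is blocked by the formyl group. If the O4 allyl group takes C3 first, the O2 allyl group can still reach C5 through the ortho-dienone and a Cope shift, so all pathways should converge on 4. The amine solvent suppresses acid-catalysed cyclisation of the ortho-allylphenols.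

Step 3
Reactants: 4 2,4-dihydroxy-3,5-bis(prop-2-enyl)benzaldehyde
Product: 5 2-hydroxy-4-(methoxymethoxy)-3,5-bis(prop-2-enyl)benzaldehyde
Conditions: MOMCl (1.1 equiv), K2CO3, acetone, 0 °C to rt
Reagents that add atoms: chloromethyl methyl ether (MOMCl), COCCl
Why: Selective O-alkylation to the methoxymethyl ether; the 4-OH para to the formyl group is the more acidic, whereas the 2-OH is held in a hydrogen bond to the aldehyde, so one equivalent of reagent should go to O4.

Step 4
Reactants: 5 2-hydroxy-4-(methoxymethoxy)-3,5-bis(prop-2-enyl)benzaldehyde; 6 2-methylbut-2-ene
Product: 7 2-hydroxy-4-(methoxymethoxy)-3,5-bis(3-methylbut-2-enyl)benzaldehyde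
Conditions: RuCl2(=CHPh)(PCy3)(H2IMes) (second-generation Grubbs catalyst, 5 mol%), 6 (large excess)/CH2Cl2, 40 °C, sealed tube
Reagents that add atoms: none
Why: Twofold olefin cross-metathesis with 2-methylbut-2-ene, the standard conversion of an allylarene into a prenylarene; the trisubstituted product alkene re-enters the cycle only slowly, so excess 6 should carry both chains to the prenyl stage. The meta relation of the two allyl groups rules out ring-closing metathesis.

Step 5
Reactants: 8 2-bromo-1-(4-hydroxyphenyl)ethanone
Product: 9 2-bromo-1-[4-(methoxymethoxy)phenyl]ethanone
Conditions: MOMCl (1.3 equiv), i-Pr2NEt (1.5 equiv), CH2Cl2, 0 °C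
Reagents that add atoms: chloromethyl methyl ether (MOMCl), COCCl
Why: O-Methoxymethylation of an acidic para-acylphenol with a hindered amine base; the chloromethyl ether is far more electrophilic than the α-bromoketone, so at 0 °C the phenol should be capped before it can alkylate another molecule of 8.

Step 6
Reactants: 7 2-hydroxy-4-(methoxymethoxy)-3,5-bis(3-methylbut-2-enyl)benzaldehyde; 9 2-bromo-1-[4-(methoxymethoxy)phenyl]ethanone
Product: 10 4-(methoxymethoxy)-2-[2-[4-(methoxymethoxy)phenyl]-2-oxoethoxy]-3,5-bis(3-methylbut-2-enyl)benzaldehyde
Conditions: K2CO3 (1.5 equiv), acetone, rt
Reagents that add atoms: none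
Why: Williamson ether synthesis (SN2) with a highly reactive phenacyl bromide, forming O1–C2; mild carbonate in acetone at room temperature is chosen so that the ether can be isolated before the base effects aldol closure onto the aldehyde (the Rap–Stoermer pathway).

Step 7
Reactants: 10 4-(methoxymethoxy)-2-[2-[4-(methoxymethoxy)phenyl]-2-oxoethoxy]-3,5-bis(3-methylbut-2-enyl)benzaldehyde
Product: 11 racemic 3-hydroxy-7-(methoxymethoxy)-3-[4-(methoxymethoxy)phenyl]-6,8-bis(3-methylbut-2-enyl)chroman-4-one
Conditions: 2-(pentafluorophenyl)-6,7-dihydro-5H-pyrrolo[2,1-c][1,2,4]triazol-2-ium tetrafluoroborate (15 mol%), Et3N (15 mol%), toluene, 40 °C, argon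
Reagents that add atoms: none
Why: Et3N frees the triazolylidene, which adds to the aldehyde carbon of 10; proton transfer gives the Breslow intermediate, an enaminol whose former aldehyde carbon (the future C4) is nucleophilic. This acyl anion equivalent attacks the tethered aryl ketone carbonyl (the future C3) and forms the C3–C4 bond; proton transfer and loss of the carbene restore the C4 carbonyl and leave the tertiary C3 hydroxyl. The closest known reaction type is the carbene-catalysed intramolecular crossed aldehyde–ketone benzoin reaction of 2-(2-oxoalkoxy)benzaldehydes to 3-hydroxychroman-4-ones. The pyranone ring closes in the 6-exo-trig mode. The new stereocentre at C3 forms without control, as the racemate, because the catalyst is achiral and 10 has no stereogenic element; none is needed, since step 8 removes the centre. The step needs chemoselectivity: the crossed closure must beat aldehyde–aldehyde dimerisation and the base-induced aldol attack of the O–CH2 carbon on the aldehyde. The intramolecular six-membered delivery, the α-aryloxy group that activates the ketone as acceptor, and a weak amine base used only in catalytic amount should secure this; the ketone cannot form a Breslow intermediate, so donor and acceptor roles are fixed.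

Step 8
Reactants: 11 racemic 3-hydroxy-7-(methoxymethoxy)-3-[4-(methoxymethoxy)phenyl]-6,8-bis(3-methylbut-2-enyl)chroman-4-one
Product: 12 7-(methoxymethoxy)-3-[4-(methoxymethoxy)phenyl]-6,8-bis(3-methylbut-2-enyl)chromen-4-one
Conditions: Burgess reagent (MeO2C–N(−)–SO2–N(+)Et3, 2 equiv), toluene, 70 °C
Reagents that add atoms: none
Why: Dehydration of a tertiary alcohol with the Burgess reagent through the sulfamate ester and syn elimination; only C2 carries hydrogens next to the carbinol, so the double bond can form only between C2 and C3 and gives the conjugated pyranone. The neutral conditions spare the acetals and the prenyl groups, and the C3 stereocentre is removed.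

Step 9
Reactants: 12 7-(methoxymethoxy)-3-[4-(methoxymethoxy)phenyl]-6,8-bis(3-methylbut-2-enyl)chromen-4-one
Product: 13 7-hydroxy-3-(4-hydroxyphenyl)-6,8-bis(3-methylbut-2-enyl)chromen-4-one
Conditions: HCl (3 M aq.)/MeOH, 50 °C
Reagents that add atoms: none
Why: Acid-catalysed acetal cleavage of both methoxymethyl ethers by exchange with methanol; dilute acid at moderate temperature is the usual unmasking for prenylated phenols. The reaction is stopped as soon as both ethers are gone, so that the 7-OH does not add to a neighbouring prenyl group.

## Compound list

1 | 2,4-dihydroxybenzaldehyde | O=Cc1ccc(O)cc1O | starting material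
2 | allyl bromide (3-bromoprop-1-ene) | C=CCBr | starting material
3 | 2,4-bis(prop-2-enyloxy)benzaldehyde | O=Cc1ccc(OCC=C)cc1OCC=C | intermediate
4 | 2,4-dihydroxy-3,5-bis(prop-2-enyl)benzaldehyde | O=Cc1cc(CC=C)c(O)c(CC=C)c1O | intermediate
5 | 2-hydroxy-4-(methoxymethoxy)-3,5-bis(prop-2-enyl)benzaldehyde | O=Cc1cc(CC=C)c(OCOC)c(CC=C)c1O | intermediate
6 | 2-methylbut-2-ene | CC=C(C)C | starting material
7 | 2-hydroxy-4-(methoxymethoxy)-3,5-bis(3-methylbut-2-enyl)benzaldehyde | O=Cc1cc(CC=C(C)C)c(OCOC)c(CC=C(C)C)c1O | intermediate
8 | 2-bromo-1-(4-hydroxyphenyl)ethanone | O=C(CBr)c1ccc(O)cc1 | starting material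
9 | 2-bromo-1-[4-(methoxymethoxy)phenyl]ethanone | COCOc1ccc(cc1)C(=O)CBr | intermediate
10 | 4-(methoxymethoxy)-2-[2-[4-(methoxymethoxy)phenyl]-2-oxoethoxy]-3,5-bis(3-methylbut-2-enyl)benzaldehyde | O=Cc1cc(CC=C(C)C)c(OCOC)c(CC=C(C)C)c1OCC(=O)c1ccc(OCOC)cc1 | intermediate
11 | racemic 3-hydroxy-7-(methoxymethoxy)-3-[4-(methoxymethoxy)phenyl]-6,8-bis(3-methylbut-2-enyl)chroman-4-one | O=C1c2cc(CC=C(C)C)c(OCOC)c(CC=C(C)C)c2OCC1(O)c1ccc(OCOC)cc1 | intermediate
12 | 7-(methoxymethoxy)-3-[4-(methoxymethoxy)phenyl]-6,8-bis(3-methylbut-2-enyl)chromen-4-one | O=c1c(-c2ccc(OCOC)cc2)coc2c(CC=C(C)C)c(OCOC)c(CC=C(C)C)cc12 | intermediate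
13 | 7-hydroxy-3-(4-hydroxyphenyl)-6,8-bis(3-methylbut-2-enyl)chromen-4-one | CC(C)=CCc1cc2c(=O)c(-c3ccc(O)cc3)coc2c(CC=C(C)C)c1O | target

## Step count and risks

Total step count: 9. Longest linear sequence: 8 steps (steps 1 to 4 and 6 to 9); step 5 is the only branch.

**Step 7 (key step).**
- Most likely failure: the base that frees the carbene also enolises the α-aryloxy ketone, and aldol closure onto the aldehyde with loss of water (benzofuran formation) outruns a slow carbene addition to an electron-rich, ortho-alkoxylated aldehyde. Reversal of the benzoin addition is the second risk.
- Fallback: it gives up the C3–C4 closure, attaches ring B by cross-coupling, sets out from 7 and comes back at 12. Addition of MeMgBr (excess, THF, 0 °C) to 7 should give racemic 2-(1-hydroxyethyl)-5-(methoxymethoxy)-4,6-bis(3-methylbut-2-enyl)phenol F1. Oxidation with MnO2 in CH2Cl2 should give 1-[2-hydroxy-4-(methoxymethoxy)-3,5-bis(3-methylbut-2-enyl)phenyl]ethanone F2. Condensation with N,N-dimethylformamide dimethyl acetal should give the enaminone (E)-3-(dimethylamino)-1-[2-hydroxy-4-(methoxymethoxy)-3,5-bis(3-methylbut-2-enyl)phenyl]prop-2-en-1-one F3. Iodine in chloroform should close it to 3-iodo-7-(methoxymethoxy)-6,8-bis(3-methylbut-2-enyl)chromen-4-one F4. Suzuki coupling of F4 with 4-(methoxymethoxy)phenylboronic acid (Pd(PPh3)4, K2CO3, aqueous 1,2-dimethoxyethane, 80 °C) should then give 12.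

**Step 2.**
- Most likely failure: the O2 allyl group migrates onto the formyl-bearing carbon with loss of the formyl group, or the second migration stays incomplete at the temperature the aldehyde tolerates.
- Fallback: two single, chelation-directed rearrangements, setting out from 1 and coming back at 4. One equivalent of 2 with K2CO3 in acetone should alkylate only the free 4-OH and give 2-hydroxy-4-(prop-2-enyloxy)benzaldehyde F5. Heating in PhNEt2 should move the allyl group to C3, the position favoured by the hydrogen-bonded ortho-hydroxy aldehyde, giving 2,4-dihydroxy-3-(prop-2-enyl)benzaldehyde F6. A second O-allylation at O4 should give 2-hydroxy-3-(prop-2-enyl)-4-(prop-2-enyloxy)benzaldehyde F7, whose only free ortho position is C5, so a second Claisen rearrangement should give 4.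

**Step 6.**
- Most likely failure: aldol condensation of the product under the alkylation base before it can be isolated, or slow alkylation of the hindered, hydrogen-bonded phenol that forces harsher conditions and so invites that condensation.
- Fallback: a base-free ether formation, setting out from 9 (with 7) and coming back at 10. Sodium formate in aqueous ethanol at reflux should convert 9 by displacement and hydrolysis of the formate ester into 2-hydroxy-1-[4-(methoxymethoxy)phenyl]ethanone F8. Mitsunobu coupling of F8 with 7 (PPh3, diisopropyl azodicarboxylate, THF, 0 °C to rt) should then give 10 under neutral conditions.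

**Step 8.**
- Most likely failure: slow departure of the sulfamate from a carbon flanked by a carbonyl group, so that 11 is recovered or an aryl or acyl shift competes.
- Fallback: a two-stage elimination with an external base, setting out from 11 and coming back at 12. Methanesulfonyl chloride and Et3N (CH2Cl2, −20 °C, sulfene pathway) should give the racemic mesylate [7-(methoxymethoxy)-3-[4-(methoxymethoxy)phenyl]-6,8-bis(3-methylbut-2-enyl)-4-oxochroman-3-yl] methanesulfonate F9. DBU in toluene at 80 °C should then remove a C2 hydrogen in an anti E2 elimination and give 12.

**Step 9.**
- Most likely failure: acid-catalysed addition of the freed 7-OH to a flanking prenyl group (chroman formation) while the second acetal is still being cleaved.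
- Fallback: silyl transfer replaces protic hydrolysis, setting out from 12 and coming back at 13. Trimethylsilyl triflate with 2,2'-bipyridyl in CH2Cl2 at 0 °C should exchange both aryl acetals for silyl ethers, giving 6,8-bis(3-methylbut-2-enyl)-7-(trimethylsilyloxy)-3-[4-(trimethylsilyloxy)phenyl]chromen-4-one F10. Addition of water at room temperature should then hydrolyse F10 to 13 without exposing the free phenol to strong acid.

## Further compounds

F1 | step 7 | racemic 2-(1-hydroxyethyl)-5-(methoxymethoxy)-4,6-bis(3-methylbut-2-enyl)phenol | CC(O)c1cc(CC=C(C)C)c(OCOC)c(CC=C(C)C)c1O
F2 | step 7 | 1-[2-hydroxy-4-(methoxymethoxy)-3,5-bis(3-methylbut-2-enyl)phenyl]ethanone | CC(=O)c1cc(CC=C(C)C)c(OCOC)c(CC=C(C)C)c1O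
F3 | step 7 | (E)-3-(dimethylamino)-1-[2-hydroxy-4-(methoxymethoxy)-3,5-bis(3-methylbut-2-enyl)phenyl]prop-2-en-1-one | CN(C)/C=C/C(=O)c1cc(CC=C(C)C)c(OCOC)c(CC=C(C)C)c1O
F4 | step 7 | 3-iodo-7-(methoxymethoxy)-6,8-bis(3-methylbut-2-enyl)chromen-4-one | O=c1c(I)coc2c(CC=C(C)C)c(OCOC)c(CC=C(C)C)cc12
F5 | step 2 | 2-hydroxy-4-(prop-2-enyloxy)benzaldehyde | O=Cc1ccc(OCC=C)cc1O
F6 | step 2 | 2,4-dihydroxy-3-(prop-2-enyl)benzaldehyde | O=Cc1ccc(O)c(CC=C)c1O
F7 | step 2 | 2-hydroxy-3-(prop-2-enyl)-4-(prop-2-enyloxy)benzaldehyde | O=Cc1ccc(OCC=C)c(CC=C)c1O
F8 | step 6 | 2-hydroxy-1-[4-(methoxymethoxy)phenyl]ethanone | COCOc1ccc(cc1)C(=O)CO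
F9 | step 8 | racemic [7-(methoxymethoxy)-3-[4-(methoxymethoxy)phenyl]-6,8-bis(3-methylbut-2-enyl)-4-oxochroman-3-yl] methanesulfonate | CS(=O)(=O)OC1(COc2c(CC=C(C)C)c(OCOC)c(CC=C(C)C)cc2C1=O)c1ccc(OCOC)cc1
F10 | step 9 | 6,8-bis(3-methylbut-2-enyl)-7-(trimethylsilyloxy)-3-[4-(trimethylsilyloxy)phenyl]chromen-4-one | C[Si](C)(C)Oc1ccc(cc1)-c1coc2c(CC=C(C)C)c(O[Si](C)(C)C)c(CC=C(C)C)cc2c1=O
A1 | alternative 1 | 7-hydroxy-6,8-bis(3-methylbut-2-enyl)-3-[4-(triisopropylsilyloxy)phenyl]chromen-4-one | CC(C)=CCc1cc2c(=O)c(-c3ccc(O[Si](C(C)C)(C(C)C)C(C)C)cc3)coc2c(CC=C(C)C)c1O
A2 | alternative 1 | 7-hydroxy-3-(4-hydroxyphenyl)chromen-4-one | O=c1c(-c2ccc(O)cc2)coc2cc(O)ccc12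
A3 | alternative 2 | ethyl 2,4-dihydroxy-3,5-bis(3-methylbut-2-enyl)benzoate | CCOC(=O)c1cc(CC=C(C)C)c(O)c(CC=C(C)C)c1O
A4 | alternative 3 | 7-(methoxymethoxy)-3-[4-(methoxymethoxy)phenyl]-6,8-bis(3-methylbut-2-enyl)chromen-4-one | COCOc1ccc(cc1)-c1coc2c(CC=C(C)C)c(OCOC)c(CC=C(C)C)cc2c1=O
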